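**Retrosynthetic overview** (cembrane numbering: C1 carries the isopropenyl group, C2 the ring OAc, C4 the CH2OAc carbon C18, C7 the OH)
1. The target comes from the macrocyclic 2-ol by C2 acetylation and C7 desilylation in one flask.
2. The only ring (14-membered) is closed at C1–C2 by a catalytic asymmetric type-I carbonyl-ene reaction of an acyclic enal with its own prenyl terminus; loss of a methyl H gives the isopropenyl group, as in the cembrene-A closure, and C1 and C2 are set together.
3. The acyclic enal comes from a C4–C5 B-alkyl Suzuki coupling of a C5 alkylborane with (Z)-4-acetoxy-3-iodobut-2-enal (from but-2-yne-1,4-diol; geometry from anti-hydroiodination).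
4. The C5–C17 piece comes from Cu-catalysed anti-carbomagnesiation (MeMgBr) of (S)-pent-1-en-4-yn-3-ol with geranyl bromide trapping (8Z alkene, C9–C10 bond); C7 comes from a Sharpless kinetic resolution.
5. Ring order: a single ring, formed in step 8 of 9.

Assumption: rac-pent-1-en-4-yn-3-ol is bought (otherwise one step from acrolein and ethynylmagnesium bromide); the target is read as 1R,2S,7S with C2/C5 cis across C3=C4 (3E by CIP), 8Z and 11E.

Step 1
Reactants: 1 but-2-yne-1,4-diol
Product: 2 4-hydroxybut-2-yn-1-yl acetate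
Conditions: Ac2O (0.33 equiv), pyridine, DMAP (cat.), THF, 0 °C → rt
Reagents that add atoms: acetic anhydride, CC(=O)OC(C)=O
Why: Statistical mono-esterification of the symmetric diol (threefold excess) with limiting Ac2O stops at the monoacetate, which is separated from the water-soluble diol and a little diacetate.

Step 2
Reactants: 2 4-hydroxybut-2-yn-1-yl acetate
Product: 3 4-oxobut-2-yn-1-yl acetate
Conditions: activated MnO2 (15 equiv), CH2Cl2, rt
Reagents that add atoms: none
Why: MnO2 oxidation of an activated (propargylic) primary alcohol gives the conjugated ynal and leaves the acetate alone.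

Step 3
Reactants: 3 4-oxobut-2-yn-1-yl acetate
Product: 4 (2Z)-2-iodo-4-oxobut-2-en-1-yl acetate
Conditions: NaI (1.5 equiv), AcOH, rt, dark, 1 h; used at once
Reagents that add atoms: sodium iodide, [Na+].[I-]
Why: In this anti-hydroiodination of an alkynyl carbonyl compound, iodide adds to the β-carbon and the allenolate is protonated anti, so the kinetic Z-β-iodoenal (I cis to CHO) forms, which fixes C2 cis to the future C5 and C18 trans to C2.

Step 4
Reactants: 5 rac-pent-1-en-4-yn-3-ol
Product: 6 (3S)-pent-1-en-4-yn-3-ol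
Conditions: Ti(OiPr)4 (0.15 equiv), L-(+)-DIPT (0.2 equiv), t-BuOOH (0.6 equiv), 4 Å MS, CH2Cl2, −20 °C, to about 60% conversion
Reagents that add atoms: none
Why: In this Sharpless kinetic resolution with L-(+)-tartrate the (R)-vinyl carbinol is epoxidised faster, so the recovered alcohol is the (S)-enantiomer (C7 of the target) in high ee.

Step 5
Reactants: 6 (3S)-pent-1-en-4-yn-3-ol; 7 geranyl bromide, (2E)-1-bromo-3,7-dimethylocta-2,6-diene
Product: 9 (3S,4Z,7E)-4,8,12-trimethyltrideca-1,4,7,11-tetraen-3-ol, via (5S)-5-ethenyl-4-methyl-2,5-dihydro-1,2-oxamagnesole 8 (not isolated)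
Conditions: MeMgBr (2.5 equiv), CuI (15 mol %), THF/Et2O, −20 °C → rt, 12 h; then 7 (2 equiv), 0 °C → rt; aq NH4Cl
Reagents that add atoms: methylmagnesium bromide, C[Mg]Br
Why: Copper-catalysed anti-carbomagnesiation of the terminal propargylic alkoxide (Duboudin–Jousseaume type, directed by the O–Mg chelate) puts CH3 on C8 and Mg on C9 cis to C7, and Cu-catalysed SN2 allylation of this vinylmagnesium with geranyl bromide gives the 8Z skipped diene with retention while C7 is untouched.

Step 6
Reactants: 9 (3S,4Z,7E)-4,8,12-trimethyltrideca-1,4,7,11-tetraen-3-ol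
Product: 10 tert-butyldimethyl{[(3S,4Z,7E)-4,8,12-trimethyltrideca-1,4,7,11-tetraen-3-yl]oxy}silane
Conditions: TBSCl, imidazole, DMF, rt
Reagents that add atoms: tert-butyldimethylsilyl chloride, CC(C)(C)[Si](C)(C)Cl
Why: Standard silylation masks the only hydroxyl, so it cannot be acetylated later or form a hemiacetal with the aldehyde.

Step 7
Reactants: 10 tert-butyldimethyl{[(3S,4Z,7E)-4,8,12-trimethyltrideca-1,4,7,11-tetraen-3-yl]oxy}silane; 4 (2Z)-2-iodo-4-oxobut-2-en-1-yl acetate
Product: 12 (2E,6S,7Z,10E)-3-(acetoxymethyl)-6-[(tert-butyldimethylsilyl)oxy]-7,11,15-trimethylhexadeca-2,7,10,14-tetraenal, via 9-[(3S,4Z,7E)-3-[(tert-butyldimethylsilyl)oxy]-4,8,12-trimethyltrideca-4,7,11-trien-1-yl]-9-borabicyclo[3.3.1]nonane 11 (not isolated)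
Conditions: 9-BBN dimer (0.6 equiv), THF, 0 °C → rt; then degassed aq Cs2CO3 (3 equiv), 4 (1.2 equiv), Pd(dppf)Cl2 (5 mol %), AsPh3 (10 mol %), DMF, rt, dark
Reagents that add atoms: 9-borabicyclo[3.3.1]nonane (9-BBN-H), B1C2CCCC1CCC2 (gives the boryl group of 11; only its H remains in 12)
Why: 9-BBN hydroborates only the monosubstituted vinyl group (anti-Markovnikov; trisubstituted alkenes are far slower), and the B-alkyl Suzuki–Miyaura coupling with the activated Z-vinyl iodide joins C4–C5 with retention of alkene geometry under mild base.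

Step 8
Reactants: 12 (2E,6S,7Z,10E)-3-(acetoxymethyl)-6-[(tert-butyldimethylsilyl)oxy]-7,11,15-trimethylhexadeca-2,7,10,14-tetraenal
Product: 13 [(1E,3S,4R,7E,10Z,12S)-12-[(tert-butyldimethylsilyl)oxy]-3-hydroxy-7,11-dimethyl-4-(prop-1-en-2-yl)cyclotetradeca-1,7,10-trien-1-yl]methyl acetate
Conditions: confined chiral imidodiphosphorimidate (IDPi) Brønsted acid (5 mol %), CHCl3, −40 °C, syringe-pump addition of 12 over 12 h, final 2 mM
Reagents that add atoms: none
Why: Proposed new method: the acid-bound enal is attacked at C2 on its Re face by the distal prenyl double bond in a chair-like, concerted-asynchronous type-I carbonyl-ene transition state (both chain ends pseudo-equatorial, a methyl H passing to O), which closes the 14-membered ring at C1–C2 as in the cembrene-A cyclisation and gives the isopropenyl group with the 1R,2S (1,2-trans) relationship; the closest known reaction is the confined-acid-catalysed, trans- and enantioselective cyclisation of neral to isopiperitenol (same enal/prenyl ene core), here extended to a macrocycle under high dilution with the catalyst antipode that gives the (1S,6R) series there.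

Step 9
Reactants: 13 [(1E,3S,4R,7E,10Z,12S)-12-[(tert-butyldimethylsilyl)oxy]-3-hydroxy-7,11-dimethyl-4-(prop-1-en-2-yl)cyclotetradeca-1,7,10-trien-1-yl]methyl acetate
Product: 15 [(1E,3S,4R,7E,10Z,12S)-3-acetoxy-12-hydroxy-7,11-dimethyl-4-(prop-1-en-2-yl)cyclotetradeca-1,7,10-trien-1-yl]methyl acetate (CNP0097266.2), via [(1E,3S,4R,7E,10Z,12S)-3-acetoxy-12-[(tert-butyldimethylsilyl)oxy]-7,11-dimethyl-4-(prop-1-en-2-yl)cyclotetradeca-1,7,10-trien-1-yl]methyl acetate 14 (not isolated)
Conditions: Ac2O (3 equiv), DMAP (0.2 equiv), pyridine, THF, 0 °C → rt; MeOH quench; then HF·pyridine, 0 °C → rt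
Reagents that add atoms: acetic anhydride, CC(=O)OC(C)=O
Why: DMAP-catalysed esterification of the C2 alcohol, then (after excess Ac2O is destroyed) buffered fluoride desilylation of the C7 TBS ether in the same flask, leaves both acetates and all stereocentres untouched.

**Compound list**
1 | but-2-yne-1,4-diol | OCC#CCO | starting material
2 | 4-hydroxybut-2-yn-1-yl acetate | CC(=O)OCC#CCO | intermediate
3 | 4-oxobut-2-yn-1-yl acetate | CC(=O)OCC#CC=O | intermediate
4 | (2Z)-2-iodo-4-oxobut-2-en-1-yl acetate | CC(=O)OC/C(I)=C/C=O | intermediate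
5 | rac-pent-1-en-4-yn-3-ol | C#CC(O)C=C | starting material
6 | (3S)-pent-1-en-4-yn-3-ol | C#C[C@@H](O)C=C | intermediate
7 | geranyl bromide, (2E)-1-bromo-3,7-dimethylocta-2,6-diene | BrC/C=C(\C)CCC=C(C)C | starting material
8 | (5S)-5-ethenyl-4-methyl-2,5-dihydro-1,2-oxamagnesole (cyclic vinylmagnesium alkoxide) | C=C[C@@H]1O[Mg]C=C1C | intermediate
9 | (3S,4Z,7E)-4,8,12-trimethyltrideca-1,4,7,11-tetraen-3-ol | C=C[C@H](O)/C(C)=C\C/C=C(\C)CCC=C(C)C | intermediate
10 | tert-butyldimethyl{[(3S,4Z,7E)-4,8,12-trimethyltrideca-1,4,7,11-tetraen-3-yl]oxy}silane | C=C[C@H](O[Si](C)(C)C(C)(C)C)/C(C)=C\C/C=C(\C)CCC=C(C)C | intermediate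
11 | 9-[(3S,4Z,7E)-3-[(tert-butyldimethylsilyl)oxy]-4,8,12-trimethyltrideca-4,7,11-trien-1-yl]-9-borabicyclo[3.3.1]nonane | B1(CC[C@H](O[Si](C)(C)C(C)(C)C)/C(C)=C\C/C=C(\C)CCC=C(C)C)C2CCCC1CCC2 | intermediate
12 | (2E,6S,7Z,10E)-3-(acetoxymethyl)-6-[(tert-butyldimethylsilyl)oxy]-7,11,15-trimethylhexadeca-2,7,10,14-tetraenal | O=C/C=C(/COC(C)=O)CC[C@H](O[Si](C)(C)C(C)(C)C)/C(C)=C\C/C=C(\C)CCC=C(C)C | intermediate
13 | [(1E,3S,4R,7E,10Z,12S)-12-[(tert-butyldimethylsilyl)oxy]-3-hydroxy-7,11-dimethyl-4-(prop-1-en-2-yl)cyclotetradeca-1,7,10-trien-1-yl]methyl acetate | C=C(C)[C@H]1CC/C(C)=C/C/C=C(/C)[C@@H](O[Si](C)(C)C(C)(C)C)CC/C(COC(C)=O)=C\[C@@H]1O | intermediate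
14 | [(1E,3S,4R,7E,10Z,12S)-3-acetoxy-12-[(tert-butyldimethylsilyl)oxy]-7,11-dimethyl-4-(prop-1-en-2-yl)cyclotetradeca-1,7,10-trien-1-yl]methyl acetate | C=C(C)[C@H]1CC/C(C)=C/C/C=C(/C)[C@@H](O[Si](C)(C)C(C)(C)C)CC/C(COC(C)=O)=C\[C@@H]1OC(C)=O | intermediate
15 | [(1E,3S,4R,7E,10Z,12S)-3-acetoxy-12-hydroxy-7,11-dimethyl-4-(prop-1-en-2-yl)cyclotetradeca-1,7,10-trien-1-yl]methyl acetate; cembrane locants (1R,2S,3E,7S,8Z,11E)-2,18-diacetoxycembra-3,8,11,15(17)-tetraen-7-ol | C=C(C)[C@H]1CC/C(C)=C/C/C=C(/C)[C@@H](O)CC/C(COC(C)=O)=C\[C@@H]1OC(C)=O | target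

**Step count:** 9 steps in total. Longest linear sequence: 6 steps (5 → 6 → 9 → 10 → 12 → 13 → 15, steps 4–9; the iodide branch, steps 1–3, joins at step 7 and is also 6 steps to the target).

**Three steps most likely to fail**

Step 8 (carbonyl-ene macrocyclisation). The confined acid may not accommodate a 14-membered transition state, the C7 centre may be mismatched with the catalyst, and acid-induced enal E/Z isomerisation or polyene side reactions can compete. The fallback keeps the C1–C2 closure but pre-activates the nucleophile, starting from 12. Selenium dioxide (cat.)/t-BuOOH oxidises the terminal E-methyl group to (2E,6S,7Z,10E,14E)-3-(acetoxymethyl)-6-[(tert-butyldimethylsilyl)oxy]-16-hydroxy-7,11,15-trimethylhexadeca-2,7,10,14-tetraenal F5. CBr4/PPh3 converts it into (2E,6S,7Z,10E,14E)-3-(acetoxymethyl)-16-bromo-6-[(tert-butyldimethylsilyl)oxy]-7,11,15-trimethylhexadeca-2,7,10,14-tetraenal F6. CrCl2 in THF at 2 mM then closes the ring by intramolecular Nozaki–Hiyama allylation through C1 (chair transition state, same 1,2-trans relationship). The product is 13 together with its (1S,2R) diastereomer, separated on silica, and the route is rejoined at 13.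

Step 5 (one-pot carbomagnesiation/geranylation). The chelated vinylmagnesium may allylate sluggishly or with some SN2′ attack, and excess MeMgBr consumes geranyl bromide. The fallback starts from 6: the same carbomagnesiation is quenched with iodine to give (3S,4Z)-5-iodo-4-methylpenta-1,4-dien-3-ol F1. Silylation with TBSCl/imidazole gives tert-butyl{[(3S,4Z)-5-iodo-4-methylpenta-1,4-dien-3-yl]oxy}dimethylsilane F2. Iodine–lithium exchange (t-BuLi), transmetalation to zinc (ZnBr2) and Pd(PPh3)4-catalysed alkenyl–allyl coupling with 7 rejoin the route at 10.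

Step 7 (Suzuki coupling with a β-iodoenal). The iodoenal 4 may suffer from base, from aldehyde reduction by the borane, or from loss of alkene geometry in 12. The fallback starts from 4 and couples at the alcohol oxidation level: NaBH4/CeCl3 (MeOH, −40 °C) reduces 4 to (2Z)-4-hydroxy-2-iodobut-2-en-1-yl acetate F3. B-alkyl Suzuki coupling of borane 11 with F3 gives [(2E,5S,6Z,9E)-5-[(tert-butyldimethylsilyl)oxy]-2-(2-hydroxyethylidene)-6,10,14-trimethylpentadeca-6,9,13-trien-1-yl] acetate F4. Neutral MnO2 oxidation of the allylic alcohol then gives 12 without isomerisation.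

**Further compounds**
F1 | step 5 | (3S,4Z)-5-iodo-4-methylpenta-1,4-dien-3-ol | C=C[C@H](O)/C(C)=C\I
F2 | step 5 | tert-butyl{[(3S,4Z)-5-iodo-4-methylpenta-1,4-dien-3-yl]oxy}dimethylsilane | C=C[C@H](O[Si](C)(C)C(C)(C)C)/C(C)=C\I
F3 | step 7 | (2Z)-4-hydroxy-2-iodobut-2-en-1-yl acetate | CC(=O)OC/C(I)=C/CO
F4 | step 7 | [(2E,5S,6Z,9E)-5-[(tert-butyldimethylsilyl)oxy]-2-(2-hydroxyethylidene)-6,10,14-trimethylpentadeca-6,9,13-trien-1-yl] acetate | OC/C=C(/COC(C)=O)CC[C@H](O[Si](C)(C)C(C)(C)C)/C(C)=C\C/C=C(\C)CCC=C(C)C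
F5 | step 8 | (2E,6S,7Z,10E,14E)-3-(acetoxymethyl)-6-[(tert-butyldimethylsilyl)oxy]-16-hydroxy-7,11,15-trimethylhexadeca-2,7,10,14-tetraenal | O=C/C=C(/COC(C)=O)CC[C@H](O[Si](C)(C)C(C)(C)C)/C(C)=C\C/C=C(\C)CC/C=C(\C)CO
F6 | step 8 | (2E,6S,7Z,10E,14E)-3-(acetoxymethyl)-16-bromo-6-[(tert-butyldimethylsilyl)oxy]-7,11,15-trimethylhexadeca-2,7,10,14-tetraenal | O=C/C=C(/COC(C)=O)CC[C@H](O[Si](C)(C)C(C)(C)C)/C(C)=C\C/C=C(\C)CC/C=C(\C)CBr
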